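## Analysis of the target

The target 13 is a flavanone, that is, a chroman-4-one. Ring A (C4a to C8a) carries methoxy groups at C5 and C7, ring C is the O1–C2–C3–C4(=O) heterocycle, and ring B, a 2,3,4-trimethoxyphenyl group, sits on C2. The only stereocentre is C2, of S configuration (O1 > aryl > C3 > H); it is benzylic to an electron-rich ring, bonded to O1 and β to the C4 carbonyl. This makes it fragile: base that enolises C3 can expel the phenoxide O1 (retro-oxa-Michael) to a 2'-hydroxychalcone that recloses without facial bias, and acid can ionise the C2–O1 bond with help from the ortho and para methoxy groups of ring B. The five aryl methyl ethers, above all the C5 ether peri to the carbonyl, forbid hard Lewis acids late in the route, and the two electron-rich rings forbid unselective oxidants. The difficulty is therefore not the skeleton, which comes from two benzenoid pieces and a two-carbon unit, but setting one labile stereocentre and then never exposing the enolisable β-aryloxy ketone to base. The feature exploited is that O1 bridges the sp3 carbinol carbon C2 and the aromatic carbon C8a of ring A. If ring C is closed by joining O1 to C8a, from a C2 alcohol and a C8a bromide, the C2–O bond is made early in an open-chain alcohol and is never broken again. The C4 carbonyl is carried through that closure as an exocyclic methylene, so that no β-hydroxy or β-aryloxy ketone ever meets the base.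

## Retrosynthetic reasoning

**13 to 11 (C4=O from C4=CH2).** The last operation is chosen to be neutral and to touch only C4: the carbonyl oxygen is introduced by cleaving the exocyclic double bond of 11, through diol 12. Cutting here rather than at a ring bond means that the flavanone exists only after every basic step is over. The forward reaction must oxidise a 1,1-disubstituted styrene-type alkene without attacking two electron-rich arenes.

**11 to 10 (O1–C8a).** Ring C is opened at the aryl–oxygen bond, which gives the open-chain (S)-alcohol 10 with bromine on C8a. Cutting O1–C2 instead would make the stereocentre the electrophile, with inversion or ionisation at an electron-rich benzylic carbon. Cutting C2–C3 or C3–C4 would first demand an aryl ether of the chiral carbinol. With O1–C8a as the bond formed, C2 is a bystander and its configuration is carried through unchanged. The forward reaction must make an aryl–oxygen bond from a secondary alkoxide without β-hydride loss.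

**10 to 9 to 8 (protecting group and C4=CH2).** Alcohol 10 is traced to its silyl ether 9, and the methylene of 9 to the ketone of 8. The C=CH2 bond is cut because a ketone is the natural outcome of an aldol construction. The silyl ether is there only so that methylenation does not meet a free β-hydroxy ketone, which could undergo retro-aldol cleavage. The forward reaction must transfer a methylene group to a hindered, enolisable β-silyloxy aryl ketone under non-basic conditions.

**8 to 7 to 4 + 5 (C2–C3).** The β-hydroxy ketone 7 is cut at the aldol bond between C2 and C3. This is the one C–C disconnection that splits the molecule into two aromatic halves of similar size and creates the stereocentre in the same event. It leads to aldehyde 5, which is bought with all three ring B methoxy groups, and to enol silane 4. The forward reaction must add 4 to the Si face of 5; it passes through silyl aldolate 6.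

**4 to 3 to 1 + 2 (C4–C4a).** Enol silane 4 comes from methyl ketone 3, and 3 is cut at the aryl–carbonyl bond to give bromoarene 1 and acyl chloride 2. Ring A is thereby bought complete, with both methoxy groups and with the bromine that becomes the leaving group of the ring closure. The forward acylation must go ortho to bromine and para to a methoxy group, the position at which 1 is normally formylated and halogenated.

## Alternatives that were turned down

**Alternative 1:** Hetero-Diels–Alder construction of ring C before ring A.
- Disconnection: C2–C3 and O1–C8a are cut together. Ring C goes back to aldehyde 5 and 1-methoxy-3-(trimethylsilyloxy)buta-1,3-diene (A2); ring A is left to be built afterwards.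
- Forward key step: a chiral Lewis acid catalyses the cycloaddition of 5 and A2. After loss of the methoxy and silyl groups of the diene this gives (2S)-2-(2,3,4-trimethoxyphenyl)-2,3-dihydro-4H-pyran-4-one (A1).
- For it: this is one of the most dependable catalytic asymmetric reactions of aromatic aldehydes. It sets C2 and closes ring C in one step. On the installation of the stereocentre it is at least as strong as the aldol addition used here, and probably stronger.
- Against it: A1 contains nothing of ring A. Four carbons, two oxygen substituents and an aromatisation must be grafted onto the C4a=C8a double bond of a base-sensitive vinylogous ester. Its C2 centre can be lost by the same retro-oxa-Michael path as in 13. C8a carries only hydrogen in A1, so a separate C–H functionalisation or a more elaborate diene is needed. Most of the step count falls after the key step.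
- Comparison: the chosen route concedes the more elegant stereo-setting step. In return it buys ring A ready-made, with its methoxy groups and the bromine handle, and needs no arene construction.

**Alternative 2:** Biomimetic Claisen closure of ring A.
- Disconnection: C4a–C5 of ring A is cut. The precursor is methyl 3-oxo-4-[(2S)-4-oxo-2-(2,3,4-trimethoxyphenyl)-3,4-dihydro-2H-pyran-6-yl]butanoate (A4), whose side chain on C8a supplies C8, C7, C6 and C5.
- Forward key step: base generates the extended enolate through C8; C4a attacks the ester carbonyl, ring A closes as a six-membered ring and enolises to the aromatic diol (2S)-5,7-dihydroxy-2-(2,3,4-trimethoxyphenyl)chroman-4-one (A3).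
- For it: the polyketide logic places oxygen at C5 and C7 automatically and builds the whole of ring A in one step. It also gives a purpose to the dihydropyranone A1.
- Against it: A4 has three acidic sites, and the most acidic one, C6 between ketone and ester, is the wrong one. Aldol closures onto the ketone carbonyls compete. The basic medium can enolise C3 and open ring C. The product A3 is a diol, so two O-methylations follow, and the chelated C5 hydroxyl is methylated only under forcing basic conditions, which are the conditions that racemise flavanones through the chalcone. A4 itself needs several steps.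
- Comparison: the chosen route never carries free phenols and never treats a flavanone with base. It gives up the convergence on ring A, which it does not need because ring A is bought.

**Alternative 3:** Enol ether ring-closing metathesis at C3–C4.
- Disconnection: the C3=C4 bond of (2S)-4-(tert-butyldimethylsilyloxy)-5,7-dimethoxy-2-(2,3,4-trimethoxyphenyl)-2H-chromene (A5) is cut. The precursor is the diene tert-butyl({1-[2,4-dimethoxy-6-{[(1S)-1-(2,3,4-trimethoxyphenyl)prop-2-en-1-yl]oxy}phenyl]ethenyl}oxy)dimethylsilane (A6), in which both C–O bonds of O1 already exist.
- Forward key step: second-generation Grubbs catalyst joins the vinyl carbon on C2 to the enol ether carbon C4, with loss of the two terminal methylene groups, and closes ring C as A5. Mild hydrolysis of A5 would give 13.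
- For it: C4 arrives at the ketone oxidation level in masked form, so the end game needs no oxidant, and the conditions are neutral. On this point it is as good as or better than the methylene detour of the chosen route.
- Against it: A6 is an enantiopure aryl ether at a carbon that is both allylic and benzylic to an electron-rich ring. Its preparation from a hindered ortho-acyl phenol invites SN1 and SN2' scrambling. On heating it can ionise or undergo aromatic Claisen rearrangement to the free C8 position, and heat is needed to metathesise a 1,1-disubstituted enol ether flanked by two ortho substituents. In A5 the stereocentre is still allylic, so ruthenium hydride species or acid can scramble it.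
- Comparison: the chosen route forms the C2–O bond as a plain alcohol in an aldol step and closes the ring at the aryl end. The stereocentre is never allylic and never a leaving group. The price is one oxidation step at the end.

Key step: step 7

Remark on the chemistry: atoms are numbered as in the flavanone (O1, C2, C3, C4, C4a, C5 to C8, C8a) also in open-chain intermediates; in step 3 the bisphosphoramide antipode that directs addition to the Si face of the aldehyde is required and is taken to be the (S,S)-form.

## Route

Step 1
Reactants: 1 1-bromo-3,5-dimethoxybenzene; 2 acetyl chloride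
Product: 3 1-(2-bromo-4,6-dimethoxyphenyl)ethan-1-one
Conditions: AlCl3 (1.1 equiv), CH2Cl2, −10 to 0 °C; then ice/1 M HCl
Reagents that add atoms: none
Why: Friedel-Crafts acylation; the acylium ion should attack the carbon that is para to one methoxy group and ortho to the other (and ortho to bromine) rather than the more crowded carbon between the two methoxy groups, as formylation and halogenation of 1 do. One equivalent of AlCl3 at or below 0 °C should leave the methyl ether ortho to the new carbonyl intact.

Step 2
Reactants: 3 1-(2-bromo-4,6-dimethoxyphenyl)ethan-1-one
Product: 4 {[1-(2-bromo-4,6-dimethoxyphenyl)ethenyl]oxy}trimethylsilane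
Conditions: TMSOTf (1.2 equiv), Et3N (1.5 equiv), CH2Cl2, 0 °C; non-aqueous work-up (pentane, filtration)
Reagents that add atoms: trimethylsilyl trifluoromethanesulfonate (TMSOTf), C[Si](C)(C)OS(=O)(=O)C(F)(F)F
Why: Soft enolisation of a methyl ketone by the silyl triflate/amine pair gives the only possible enol silane; the aryl bromide and the methyl ethers are inert, and the dry work-up avoids hydrolysis.

Step 3
Reactants: 4 {[1-(2-bromo-4,6-dimethoxyphenyl)ethenyl]oxy}trimethylsilane; 5 2,3,4-trimethoxybenzaldehyde
Product: 7 (3S)-1-(2-bromo-4,6-dimethoxyphenyl)-3-hydroxy-3-(2,3,4-trimethoxyphenyl)propan-1-one, via trichlorosilyl aldolate 6 (not isolated)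
Conditions: SiCl4 (1.5 equiv), (S,S)-bisphosphoramide catalyst [pentamethylene-linked bis(phosphoramide) of N,N'-dimethyl-1,1'-binaphthyl-2,2'-diamine] (5 mol %), iPr2NEt (10 mol %), CH2Cl2, −78 °C; then cold sat. aq. NaHCO3
Reagents that add atoms: SiCl4, Cl[Si](Cl)(Cl)Cl (supplies the SiCl3 group of 6; none of its atoms remains in 7); water, O (supplies only the hydroxyl hydrogen of 7)
Why: Catalytic asymmetric Mukaiyama aldol addition under Lewis-base activation of SiCl4: the bisphosphoramide binds SiCl4 to give a chiral cationic trichlorosilyl species that activates 5, the enol silane adds through an open transition state to the Si face of the aldehyde, and chloride removes the Me3Si group. The (S)-carbinol centre, the future C2, is thus set by the catalyst; aromatic aldehydes with methyl ketone enol silanes are the best-behaved substrate pair of this reaction type, and the cold bicarbonate work-up should free the alcohol without dehydration.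

Step 4
Reactants: 7 (3S)-1-(2-bromo-4,6-dimethoxyphenyl)-3-hydroxy-3-(2,3,4-trimethoxyphenyl)propan-1-one
Product: 8 (3S)-1-(2-bromo-4,6-dimethoxyphenyl)-3-[(tert-butyldimethylsilyl)oxy]-3-(2,3,4-trimethoxyphenyl)propan-1-one
Conditions: TBSOTf (1.3 equiv), 2,6-lutidine (2 equiv), CH2Cl2, −78 to 0 °C
Reagents that add atoms: tert-butyldimethylsilyl trifluoromethanesulfonate (TBSOTf), CC(C)(C)[Si](C)(C)OS(=O)(=O)C(F)(F)F
Why: O-Silylation of a secondary alcohol; the hindered pyridine base is too weak to enolise the ketone or to trigger β-elimination, and the C–O bond of the stereocentre is not touched.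

Step 5
Reactants: 8 (3S)-1-(2-bromo-4,6-dimethoxyphenyl)-3-[(tert-butyldimethylsilyl)oxy]-3-(2,3,4-trimethoxyphenyl)propan-1-one
Product: 9 tert-butyl{[(1S)-3-(2-bromo-4,6-dimethoxyphenyl)-1-(2,3,4-trimethoxyphenyl)but-3-en-1-yl]oxy}dimethylsilane
Conditions: Cp2TiMe2 (3 equiv), toluene, 75 °C, dark
Reagents that add atoms: dimethyltitanocene Cp2TiMe2, C[Ti](C)(C1C=CC=C1)C1C=CC=C1 (supplies the CH2 carbon)
Why: Petasis methylenation: Cp2TiMe2 loses CH4 on heating to give Cp2Ti=CH2, which adds [2+2] to the carbonyl and cycloreverts, driven by the Ti–O bond. The reagent is not basic enough to eliminate the β-silyloxy group and does not react with the aryl bromide, which is why it is preferred to a phosphorus ylide for this hindered, enolisable ketone.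

Step 6
Reactants: 9 tert-butyl{[(1S)-3-(2-bromo-4,6-dimethoxyphenyl)-1-(2,3,4-trimethoxyphenyl)but-3-en-1-yl]oxy}dimethylsilane
Product: 10 (1S)-3-(2-bromo-4,6-dimethoxyphenyl)-1-(2,3,4-trimethoxyphenyl)but-3-en-1-ol
Conditions: Bu4NF (1.2 equiv), THF, 0 to 20 °C
Reagents that add atoms: none
Why: Fluoride-induced cleavage of the Si–O bond; the C–O bond of the stereocentre is not involved, and nothing else in 9 responds to fluoride.

Step 7
Reactants: 10 (1S)-3-(2-bromo-4,6-dimethoxyphenyl)-1-(2,3,4-trimethoxyphenyl)but-3-en-1-ol
Product: 11 (2S)-5,7-dimethoxy-4-methylidene-2-(2,3,4-trimethoxyphenyl)-3,4-dihydro-2H-chromene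
Conditions: Pd(OAc)2 (5 mol %), rac-2-(di-tert-butylphosphino)-1,1'-binaphthyl (6 mol %), Cs2CO3 (1.5 equiv), degassed toluene, 70 °C
Reagents that add atoms: none
Why: Pd(OAc)2 is reduced in the flask to a zerovalent palladium–phosphine complex, which inserts into the C8a–Br bond; carbonate-assisted exchange of bromide for the C2 alkoxide gives a divalent aryl(alkoxo)palladium chelate, and C–O reductive elimination forms O1–C8a and returns zerovalent palladium. The closest known reaction type is the palladium-catalysed intramolecular etherification of aryl bromides with secondary alcohols (Buchwald–Hartwig C–O coupling), which is established for chromans and preserves the configuration of the carbinol carbon. Ring C is closed as a six-membered ring by reductive elimination from a seven-membered oxapalladacycle, formally a 6-exo attack of O1 on the ipso carbon C8a. No stereocentre is created; C2 keeps its S configuration because neither its C–O nor its C–H bond is broken in the productive cycle. The selectivity required is reductive elimination over β-hydride elimination from the secondary benzylic alkoxide, and it is secured by the bulky, electron-rich di-tert-butyl biaryl phosphine, which enforces a low-coordinate intermediate and accelerates C–O bond formation, and by the intramolecular delivery of the alkoxide. The substrate helps in three ways: the bromide is meta to both methoxy groups and should add oxidatively without difficulty, the ortho alkenyl group cannot undergo Heck insertion because only three- or four-membered rings could result, and the exocyclic methylene at C4 removes every base-sensitive carbonyl, so that Cs2CO3 can neither cleave a β-hydroxy ketone by retro-aldol reaction nor open a finished flavanone.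

Step 8
Reactants: 11 (2S)-5,7-dimethoxy-4-methylidene-2-(2,3,4-trimethoxyphenyl)-3,4-dihydro-2H-chromene
Product: 13 (2S)-5,7-dimethoxy-2-(2,3,4-trimethoxyphenyl)-2,3-dihydro-4H-chromen-4-one, via vicinal diol 12 (not isolated)
Conditions: OsO4 (3 mol %), NaIO4 (4 equiv), 2,6-lutidine (2 equiv), 1,4-dioxane/H2O 3:1, 20 °C
Reagents that add atoms: OsO4, O=[Os](=O)(=O)=O (delivers both oxygens of 12, one of which remains as the carbonyl oxygen of 13); NaIO4, [Na+].[O-][I](=O)(=O)=O (cleaves 12 and reoxidises osmium); water, O
Why: Lemieux-Johnson oxidation: OsO4 dihydroxylates the electron-rich 1,1-disubstituted alkene, and periodate cleaves diol 12 and regenerates OsO4. The buffered, near-neutral medium at room temperature should neither oxidise the methoxyarenes, as ozone might, nor enolise the new flavanone, so C2 is not epimerised through ring opening to the chalcone.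

## Compound list

1 | 1-bromo-3,5-dimethoxybenzene | COc1cc(Br)cc(OC)c1 | starting material
2 | acetyl chloride | CC(Cl)=O | starting material
3 | 1-(2-bromo-4,6-dimethoxyphenyl)ethan-1-one | CC(=O)c1c(Br)cc(OC)cc1OC | intermediate
4 | {[1-(2-bromo-4,6-dimethoxyphenyl)ethenyl]oxy}trimethylsilane | C=C(O[Si](C)(C)C)c1c(Br)cc(OC)cc1OC | intermediate
5 | 2,3,4-trimethoxybenzaldehyde | COc1ccc(C=O)c(OC)c1OC | starting material
6 | (3S)-1-(2-bromo-4,6-dimethoxyphenyl)-3-[(trichlorosilyl)oxy]-3-(2,3,4-trimethoxyphenyl)propan-1-one (not isolated) | O=C(C[C@H](O[Si](Cl)(Cl)Cl)c1ccc(OC)c(OC)c1OC)c1c(Br)cc(OC)cc1OC | intermediate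
7 | (3S)-1-(2-bromo-4,6-dimethoxyphenyl)-3-hydroxy-3-(2,3,4-trimethoxyphenyl)propan-1-one | O=C(C[C@H](O)c1ccc(OC)c(OC)c1OC)c1c(Br)cc(OC)cc1OC | intermediate
8 | (3S)-1-(2-bromo-4,6-dimethoxyphenyl)-3-[(tert-butyldimethylsilyl)oxy]-3-(2,3,4-trimethoxyphenyl)propan-1-one | O=C(C[C@H](O[Si](C)(C)C(C)(C)C)c1ccc(OC)c(OC)c1OC)c1c(Br)cc(OC)cc1OC | intermediate
9 | tert-butyl{[(1S)-3-(2-bromo-4,6-dimethoxyphenyl)-1-(2,3,4-trimethoxyphenyl)but-3-en-1-yl]oxy}dimethylsilane | C=C(C[C@H](O[Si](C)(C)C(C)(C)C)c1ccc(OC)c(OC)c1OC)c1c(Br)cc(OC)cc1OC | intermediate
10 | (1S)-3-(2-bromo-4,6-dimethoxyphenyl)-1-(2,3,4-trimethoxyphenyl)but-3-en-1-ol | C=C(C[C@H](O)c1ccc(OC)c(OC)c1OC)c1c(Br)cc(OC)cc1OC | intermediate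
11 | (2S)-5,7-dimethoxy-4-methylidene-2-(2,3,4-trimethoxyphenyl)-3,4-dihydro-2H-chromene | COc1cc(OC)c2c(c1)O[C@H](c1ccc(OC)c(OC)c1OC)CC2=C | intermediate
12 | (2S)-4-(hydroxymethyl)-5,7-dimethoxy-2-(2,3,4-trimethoxyphenyl)-3,4-dihydro-2H-chromen-4-ol, both C4 epimers (not isolated) | COc1cc(OC)c2c(c1)O[C@H](c1ccc(OC)c(OC)c1OC)CC2(O)CO | intermediate
13 | (2S)-5,7-dimethoxy-2-(2,3,4-trimethoxyphenyl)-2,3-dihydro-4H-chromen-4-one | COc1cc(OC)c2c(c1)O[C@H](c1ccc(OC)c(OC)c1OC)CC2=O | target

## Step count and least certain steps

Total: 8 steps. Longest linear sequence: 8 steps, from 1 to 13; aldehyde 5 enters at step 3.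

**Step 7 (key step).** The most likely failure is β-hydride elimination from the palladium alkoxide of this electron-rich benzylic alcohol. It would give an aryl ketone and a palladium hydride; the hydride would then reduce the C8a–Br bond and could move the exocyclic double bond into ring C, so that both the cyclisation and the handle for step 8 are lost. A RockPhos-type ligand would be tried first, but the fallback changes the mechanism. It sets out from 10: lithium 2,2,6,6-tetramethylpiperidide (2.5 equiv) in THF, −78 to 0 °C, deprotonates the hydroxyl group and then C8–H, the only hydrogen ortho to bromine. Loss of bromide gives the aryne lithium (1S)-3-(2,3-didehydro-4,6-dimethoxyphenyl)-1-(2,3,4-trimethoxyphenyl)but-3-en-1-olate F1. Its tethered alkoxide adds to C8a, closing the six-membered ring and leaving the aryl anion at C8 next to the C7 methoxy group, which is the electronically favoured sense of addition to a 3-alkoxyaryne. Protonation on work-up returns the route at 11. No metal hydride is involved and the C2–O bond is again untouched. Metalation at C6 between the two methoxy groups is unproductive but reversible with an amide base.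

**Step 3.** The most likely failure is poor facial selectivity or low turnover. The ortho methoxy group of 5 can chelate the silicon Lewis acid, and the enol silane is flanked by two ortho substituents; loss of water from the product toward the chalcone during work-up is a second path. The fallback sets the stereocentre by epoxidation instead of aldol addition. It sets out from 3 and 5: Claisen–Schmidt condensation (KOH, EtOH, 20 °C) gives (2E)-1-(2-bromo-4,6-dimethoxyphenyl)-3-(2,3,4-trimethoxyphenyl)prop-2-en-1-one F2. Juliá–Colonna epoxidation (urea–H2O2, DBU, THF) follows, with the polyleucine antipode that delivers the (2S,3R) series, expected to be poly-D-leucine; it gives (2-bromo-4,6-dimethoxyphenyl)[(2S,3R)-3-(2,3,4-trimethoxyphenyl)oxiran-2-yl]methanone F3. SmI2 in THF/MeOH at −90 °C cleaves only the C–O bond α to the carbonyl, keeps the configuration of the benzylic carbon, and returns the route at 7. Without a strong donor additive SmI2 should leave the aryl bromide alone.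

**Step 5.** The most likely failure is slow [2+2] addition of the bulky Cp2Ti=CH2 to a carbonyl shielded on both faces by the ortho bromine and methoxy group; prolonged heating would then lead to β-elimination of the silyloxy group. The fallback is a Peterson olefination, a two-stage addition and elimination. It sets out from 8: Me3SiCH2Li with anhydrous CeCl3 in THF at −78 °C, a small and non-basic organocerium nucleophile, should add to the ketone to give (4S)-2-(2-bromo-4,6-dimethoxyphenyl)-4-[(tert-butyldimethylsilyl)oxy]-4-(2,3,4-trimethoxyphenyl)-1-(trimethylsilyl)butan-2-ol F4 as a mixture of carbinol epimers. KH in THF at 0 °C then brings about syn-elimination of the silanolate, which can only give the terminal alkene, and returns the route at 9.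

**Step 1.** The most likely failure is acylation at the carbon between the two methoxy groups, or AlCl3-promoted cleavage of the methyl ether ortho to the new carbonyl. The fallback introduces the carbon in two stages without a strong Lewis acid. It sets out from 1: Vilsmeier–Haack formylation (POCl3, DMF, 0 to 80 °C; aqueous NaOAc) gives 2-bromo-4,6-dimethoxybenzaldehyde F5. MeMgBr in THF at 0 °C gives 1-(2-bromo-4,6-dimethoxyphenyl)ethan-1-ol F6, and oxidation of this benzylic alcohol with MnO2 in CH2Cl2 returns the route at 3.

## Further compounds

F1 | step 7 | lithium (1S)-3-(2,3-didehydro-4,6-dimethoxyphenyl)-1-(2,3,4-trimethoxyphenyl)but-3-en-1-olate (aryne, not isolated) | C=C(C[C@H]([O-])c1ccc(OC)c(OC)c1OC)C1=C(OC)C=C(OC)C#C1.[Li+]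
F2 | step 3 | (2E)-1-(2-bromo-4,6-dimethoxyphenyl)-3-(2,3,4-trimethoxyphenyl)prop-2-en-1-one | O=C(/C=C/c1ccc(OC)c(OC)c1OC)c1c(Br)cc(OC)cc1OC
F3 | step 3 | (2-bromo-4,6-dimethoxyphenyl)[(2S,3R)-3-(2,3,4-trimethoxyphenyl)oxiran-2-yl]methanone | O=C(c1c(Br)cc(OC)cc1OC)[C@H]1O[C@@H]1c1ccc(OC)c(OC)c1OC
F4 | step 5 | (4S)-2-(2-bromo-4,6-dimethoxyphenyl)-4-[(tert-butyldimethylsilyl)oxy]-4-(2,3,4-trimethoxyphenyl)-1-(trimethylsilyl)butan-2-ol | C[Si](C)(C)CC(O)(C[C@H](O[Si](C)(C)C(C)(C)C)c1ccc(OC)c(OC)c1OC)c1c(Br)cc(OC)cc1OC
F5 | step 1 | 2-bromo-4,6-dimethoxybenzaldehyde | O=Cc1c(Br)cc(OC)cc1OC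
F6 | step 1 | 1-(2-bromo-4,6-dimethoxyphenyl)ethan-1-ol (racemic) | CC(O)c1c(Br)cc(OC)cc1OC
A1 | alternative 1 | (2S)-2-(2,3,4-trimethoxyphenyl)-2,3-dihydro-4H-pyran-4-one | O=C1C[C@@H](c2ccc(OC)c(OC)c2OC)OC=C1
A2 | alternative 1 | (1E)-1-methoxy-3-(trimethylsilyloxy)buta-1,3-diene | CO/C=C/C(=C)O[Si](C)(C)C
A3 | alternative 2 | (2S)-5,7-dihydroxy-2-(2,3,4-trimethoxyphenyl)chroman-4-one | Oc1cc(O)c2c(c1)O[C@H](c1ccc(OC)c(OC)c1OC)CC2=O
A4 | alternative 2 | methyl 3-oxo-4-[(2S)-4-oxo-2-(2,3,4-trimethoxyphenyl)-3,4-dihydro-2H-pyran-6-yl]butanoate | O=C1C[C@@H](c2ccc(OC)c(OC)c2OC)OC(CC(=O)CC(=O)OC)=C1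
A5 | alternative 3 | (2S)-4-(tert-butyldimethylsilyloxy)-5,7-dimethoxy-2-(2,3,4-trimethoxyphenyl)-2H-chromene | COc1cc(OC)c2c(c1)O[C@H](c1ccc(OC)c(OC)c1OC)C=C2O[Si](C)(C)C(C)(C)C
A6 | alternative 3 | tert-butyl({1-[2,4-dimethoxy-6-{[(1S)-1-(2,3,4-trimethoxyphenyl)prop-2-en-1-yl]oxy}phenyl]ethenyl}oxy)dimethylsilane | C=C(O[Si](C)(C)C(C)(C)C)c1c(OC)cc(OC)cc1O[C@@H](C=C)c1ccc(OC)c(OC)c1OC
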